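**Plan**

- Target: 15-(5-methoxy-3,6-dioxocyclohexa-1,4-dien-1-yl)pentadecanoic acid, an achiral 2-methoxy-6-alkyl-1,4-benzoquinone (ring: C1=O, C2–OMe, C4=O, C6–(CH2)14CO2H).
- Enabling feature: the C2 oxygen, the C4 oxygen and the alkyl-bearing C6 are mutually meta. Without the C1 oxygen the ring is a 5-alkylresorcinol, which at the reduced level is a 5-alkylcyclohexane-1,3-dione.
- Retrosynthesis: C1=O goes back to C1–H (para-oxidation of a phenol), and the arene goes back to the cyclohexane-1,3-dione. Ring bonds C1–C6 and C2–C3 are then cut to dimethyl malonate (C1, C2) and a methyl enone (C3–C6 with the chain), and the enone C5=C6 is cut to a C16 ω-oxo ester (Wittig).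
- Forward: the chain is prepared first (esterification, oxidation, olefination). The single ring then forms in one flask by Michael addition and Claisen closure, followed by decarboxylation, aromatisation, mono-demethylation and oxidation to the quinone.
- Stereochemistry: the target has no stereocentre. The (E)-alkene from the stabilised ylide is consumed in the annulation, and the transient ring stereocentres form racemic and vanish on aromatisation.

Key step: step 4

Remark: the cyclic 1,3-dicarbonyl intermediates are drawn as keto tautomers although they should exist largely as enols. They are racemic (diastereomer mixtures where two ring stereocentres are present), which does not matter because every ring stereocentre disappears on aromatisation.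

**Route**

Step 1
Reactants: 1 16-hydroxyhexadecanoic acid
Product: 2 methyl 16-hydroxyhexadecanoate
Conditions: MeOH, H2SO4 (cat.), reflux
Reagents that add atoms: methanol, CO
Why: Fischer esterification in a large excess of methanol should drive the ω-hydroxy acid to its methyl ester and suppress oligoester formation, leaving the primary alcohol free.

Step 2
Reactants: 2 methyl 16-hydroxyhexadecanoate
Product: 3 methyl 16-oxohexadecanoate
Conditions: TEMPO (10 mol%), PhI(OAc)2 (1.1 equiv), CH2Cl2, rt
Reagents that add atoms: none
Why: TEMPO-catalysed oxoammonium oxidation with PhI(OAc)2 as terminal oxidant should stop at the aldehyde under anhydrous conditions and leave the methyl ester untouched.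

Step 3
Reactants: 3 methyl 16-oxohexadecanoate; 4 1-(triphenylphosphoranylidene)propan-2-one
Product: 5 methyl (E)-18-oxononadec-16-enoate
Conditions: THF, reflux
Reagents that add atoms: none
Why: Wittig olefination with a ketone-stabilised ylide should give the (E)-enone selectively through reversible oxaphosphetane formation, and the ylide is too weakly basic to disturb the methyl ester.

Step 4
Reactants: 5 methyl (E)-18-oxononadec-16-enoate; 6 dimethyl malonate
Product: 8 methyl 2-(15-methoxy-15-oxopentadecyl)-4,6-dioxocyclohexane-1-carboxylate (racemic), via Michael adduct 7 (not isolated)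
Conditions: NaOMe (1.2 equiv), MeOH, reflux; then cold 1 M HCl to pH 3
Reagents that add atoms: none
Why: Sodium dimethyl malonate (its carbon becomes C1) should add in a Michael reaction to the enone β-carbon C6, forming C1–C6 and giving adduct 7. Proton exchange then gives the methyl-side ketone enolate (C3), which attacks a malonate ester carbonyl (C2) in an intramolecular Claisen (Dieckmann-type) condensation with loss of methoxide; this 6-(enolendo)-exo-trig closure forms C2–C3 and the six-membered carbocycle. The closest known reaction type is the classical malonate–enone Michael–Claisen annulation used for 5-alkylcyclohexane-1,3-diones. The stereocentres at C1 and C6 arise without control as a racemic mixture and are later removed by decarboxylation and aromatisation, so none has to be set. The step needs chemoselective ring closure, and the substrate secures it: only the C3 enolate can reach a malonate ester through a six-membered transition state (the C5 enolate would close a four-membered ring), and the chain ester lies fifteen atoms away. All esters are methyl esters, so methoxide exchange is degenerate, and deprotonation of the acidic cyclic β-dicarbonyl product pulls the equilibria forward.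

Step 5
Reactants: 8 methyl 2-(15-methoxy-15-oxopentadecyl)-4,6-dioxocyclohexane-1-carboxylate
Product: 10 15-(3,5-dioxocyclohexyl)pentadecanoic acid, via diacid 9 (not isolated)
Conditions: 2 M NaOH aq., reflux; then conc. HCl to pH 1, reflux
Reagents that add atoms: sodium hydroxide, [Na+].[OH-]
Why: Saponification of both methyl esters followed by acidification should give the β-keto acid 9, which decarboxylates on heating through the usual cyclic transition state to the 5-substituted cyclohexane-1,3-dione while the remote carboxylic acid is unaffected.

Step 6
Reactants: 10 15-(3,5-dioxocyclohexyl)pentadecanoic acid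
Product: 12 methyl 15-(3,5-dimethoxyphenyl)pentadecanoate, via enol ether ester 11 (not isolated)
Conditions: I2 (2 equiv), MeOH, reflux
Reagents that add atoms: methanol, CO
Why: Iodine–methanol oxidative aromatisation of a cyclohexane-1,3-dione: acid-catalysed enol-ether formation (11, with Fischer esterification of the chain acid by the HI released), α-iodination and loss of HI should deliver the resorcinol dimethyl ether, and any monomethyl ether or unesterified acid that accompanies it converges on 13 in step 7.

Step 7
Reactants: 12 methyl 15-(3,5-dimethoxyphenyl)pentadecanoate
Product: 13 15-(3-hydroxy-5-methoxyphenyl)pentadecanoic acid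
Conditions: NaSEt (5 equiv), DMF, 140 °C; then 1 M HCl
Reagents that add atoms: none
Why: Thiolate SN2 dealkylation should cleave the methyl ester and one aryl methyl ether, after which the phenoxide formed deactivates the ring towards loss of the second O-methyl group, so the reaction should stop at the monomethyl ether.

Step 8
Reactants: 13 15-(3-hydroxy-5-methoxyphenyl)pentadecanoic acid
Product: 14 15-(5-methoxy-3,6-dioxocyclohexa-1,4-dien-1-yl)pentadecanoic acid
Conditions: (KSO3)2NO (potassium nitrosodisulfonate, 2.5 equiv), KH2PO4 aq./acetone, rt
Reagents that add atoms: potassium nitrosodisulfonate, [K+].[K+].[O]N(S(=O)(=O)[O-])S(=O)(=O)[O-]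
Why: Teuber oxidation: one nitrosodisulfonate radical abstracts the phenolic hydrogen, a second couples at the free para carbon (C1, between the methoxy and alkyl carbons) and loss of imidodisulfonate should give the p-quinone, the near-neutral buffer sparing both the methoxyquinone and the carboxylic acid.

**Compound list**

1 | 16-hydroxyhexadecanoic acid | OCCCCCCCCCCCCCCCC(=O)O | starting material
2 | methyl 16-hydroxyhexadecanoate | OCCCCCCCCCCCCCCCC(=O)OC | intermediate
3 | methyl 16-oxohexadecanoate | O=CCCCCCCCCCCCCCCC(=O)OC | intermediate
4 | 1-(triphenylphosphoranylidene)propan-2-one | CC(=O)C=P(c1ccccc1)(c1ccccc1)c1ccccc1 | starting material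
5 | methyl (E)-18-oxononadec-16-enoate | CC(=O)/C=C/CCCCCCCCCCCCCCC(=O)OC | intermediate
6 | dimethyl malonate | COC(=O)CC(=O)OC | starting material
7 | trimethyl 2-(2-oxopropyl)hexadecane-1,1,16-tricarboxylate (Michael adduct, racemic, not isolated) | COC(=O)C(C(=O)OC)C(CC(C)=O)CCCCCCCCCCCCCCC(=O)OC | intermediate
8 | methyl 2-(15-methoxy-15-oxopentadecyl)-4,6-dioxocyclohexane-1-carboxylate (racemic, diastereomer and enol mixture) | COC(=O)C1C(=O)CC(=O)CC1CCCCCCCCCCCCCCC(=O)OC | intermediate
9 | 2-(14-carboxytetradecyl)-4,6-dioxocyclohexane-1-carboxylic acid (racemic, not isolated) | OC(=O)C1C(=O)CC(=O)CC1CCCCCCCCCCCCCCC(=O)O | intermediate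
10 | 15-(3,5-dioxocyclohexyl)pentadecanoic acid | O=C1CC(=O)CC(CCCCCCCCCCCCCCC(=O)O)C1 | intermediate
11 | methyl 15-(3-methoxy-5-oxocyclohex-3-en-1-yl)pentadecanoate (racemic, not isolated) | COC1=CC(=O)CC(CCCCCCCCCCCCCCC(=O)OC)C1 | intermediate
12 | methyl 15-(3,5-dimethoxyphenyl)pentadecanoate | COc1cc(OC)cc(CCCCCCCCCCCCCCC(=O)OC)c1 | intermediate
13 | 15-(3-hydroxy-5-methoxyphenyl)pentadecanoic acid | COc1cc(O)cc(CCCCCCCCCCCCCCC(=O)O)c1 | intermediate
14 | 15-(5-methoxy-3,6-dioxocyclohexa-1,4-dien-1-yl)pentadecanoic acid | COC1=CC(=O)C=C(CCCCCCCCCCCCCCC(=O)O)C1=O | target

**Totals**

Total step count: 8. Longest linear sequence: 8 steps (from 1 to 14).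

**Steps most likely to fail**

Step 6 (iodine–methanol aromatisation). O-methylation may be incomplete before the ring aromatises, the electron-rich arene may be iodinated by excess iodine, or the chain acid may be only partly esterified. The fallback aromatises at the β-keto ester stage with bromine and methylates afterwards. It sets out from 8: Br2 in DMF (0 °C, then 80 °C) should brominate and dehydrobrominate the ring to methyl 2,4-dihydroxy-6-(15-methoxy-15-oxopentadecyl)benzoate F1. Aqueous NaOH at reflux followed by acidification should saponify both esters and decarboxylate the 2,4-dihydroxybenzoic acid to 15-(3,5-dihydroxyphenyl)pentadecanoic acid F2. Me2SO4 with K2CO3 in refluxing acetone should then methylate both phenols and the carboxylate, and the sequence comes back to the route at 12.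

Step 8 (Teuber oxidation). The long-chain carboxylate may dissolve poorly in the aqueous buffer and react slowly as a suspension, ortho-oxidation or over-oxidation may compete, and the methoxy group may be lost from the quinone during a non-neutral work-up. The fallback installs the C1 oxygen by formylation and Dakin oxidation and ends with an oxidative demethylation, which also bypasses step 7. It sets out from 12: Vilsmeier–Haack formylation (POCl3, DMF) should occur para to one methoxy group and ortho to the chain, giving methyl 15-(2-formyl-3,5-dimethoxyphenyl)pentadecanoate F3. mCPBA in CH2Cl2 should convert the aldehyde by Baeyer–Villiger oxidation into methyl 15-[2-(formyloxy)-3,5-dimethoxyphenyl]pentadecanoate F4. KOH in aqueous MeOH under nitrogen, then acid, should cleave the formate and the chain ester to 15-(2-hydroxy-3,5-dimethoxyphenyl)pentadecanoic acid F5. (NH4)2Ce(NO3)6 in aqueous MeCN at 0 °C should oxidise this p-methoxyphenol to the p-quinone with loss of methanol, and the sequence comes back to the route at 14.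

Step 4 (key annulation). The enolisable enone may self-condense or deconjugate under methoxide before the malonate adds, the adduct may revert by retro-Michael reaction, or the Claisen closure may stall if the long-chain adduct or its sodium salt separates from methanol. The fallback builds the Michael adduct from the opposite side under Lewis-acid conditions and runs the ring closure on its own. It sets out from 3 and 6: Knoevenagel condensation (TiCl4, pyridine, THF, 0 °C to rt) should give dimethyl 2-(16-methoxy-16-oxohexadecylidene)propanedioate F6. Mukaiyama–Michael addition of 2-(trimethylsilyloxy)propene (TiCl4, CH2Cl2, −78 °C, aqueous work-up) should then give the adduct as an isolated compound, and the sequence comes back to the route at 7. Compound 7 is closed to 8 with NaOMe in MeOH/THF at reflux by the same C2–C3 Claisen condensation.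

**Further compounds**

F1 | step 6 | methyl 2,4-dihydroxy-6-(15-methoxy-15-oxopentadecyl)benzoate | COC(=O)c1c(O)cc(O)cc1CCCCCCCCCCCCCCC(=O)OC
F2 | step 6 | 15-(3,5-dihydroxyphenyl)pentadecanoic acid | Oc1cc(O)cc(CCCCCCCCCCCCCCC(=O)O)c1
F3 | step 8 | methyl 15-(2-formyl-3,5-dimethoxyphenyl)pentadecanoate | COc1cc(OC)c(C=O)c(CCCCCCCCCCCCCCC(=O)OC)c1
F4 | step 8 | methyl 15-[2-(formyloxy)-3,5-dimethoxyphenyl]pentadecanoate | COc1cc(OC)c(OC=O)c(CCCCCCCCCCCCCCC(=O)OC)c1
F5 | step 8 | 15-(2-hydroxy-3,5-dimethoxyphenyl)pentadecanoic acid | COc1cc(OC)c(O)c(CCCCCCCCCCCCCCC(=O)O)c1
F6 | step 4 | dimethyl 2-(16-methoxy-16-oxohexadecylidene)propanedioate | COC(=O)C(=CCCCCCCCCCCCCCCC(=O)OC)C(=O)OC
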